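## Structural features

Formosanatin D is an achiral hexacyclic coumaronochromone. A 4-pyranone (ring C) is fused to ring A and, across C2–C3, to a furan that is fused to ring B, so C2 carries two oxygens (O1 and the oxygen on C2') and is a ketene acetal carbon. Ring A is pentasubstituted: C4a bears the acyl carbon C4, C5 a chelated hydroxyl, C7 the oxygen and C8 the methylene of the saturated 2,2-dimethylpyran ring D, and C8a bears O1. Ring B carries oxygen at C2', C4' and C5' and carbon at C1' and C3'; the 2,2-dimethyl-2H-pyran ring E sits on C3'/C4'–O and C5' has a free hydroxyl. There is no stereocentre, so every selectivity problem is one of regiochemistry. Fragile points are the styrene-type olefin of ring E (acid, electrophiles, oxidants, hydrogenation), the hydroquinone-type ring B (oxidation), the tertiary alkyl aryl ethers of rings D and E (strong Lewis acids) and C2 (nucleophiles under forcing conditions). The real difficulty is ring A: the oxygens on C5 and C8a both flank the acyl-bearing C4a and must be told apart while the ring D carbon is placed on C8 and not on C6. The key step uses the fact that the C7–C8 enol ether of ring D can be one half of a diene: forming C8–C8a and C4a–C5 by cycloaddition puts a halogen on C8a next to ring D and a hydroxyl on C5 by construction.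

## Logic of the disconnections

31 ⇒ 30. The two acetal C–O bonds on the C5 and C5' oxygens are cut. A free C5 hydroxyl would attack the lactone carbonyl of the ring B half after the fragment coupling, and a free C5' hydroxyl is acidic and oxidisable under base and copper. There is no skeletal gain, but it makes the preceding steps safe. The forward step must be a single mild acid treatment that spares the ring E olefin, the tertiary ethers and C2.

30 ⇒ 29. O1–C8a is cut. The enol oxygen on C2 and the bromine on C8a are held in a 1,6-relationship by the ketone, so ring C can close by intramolecular O-arylation. This opens the hexacycle into two halves joined only by C3–C4. The forward step must arylate oxygen at a bromide flanked by two ortho substituents without cleaving the lactone.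

29 ⇒ 16 + 27 (through 28). C3–C4 is cut. C3 is the acidic methylene of a γ-lactone whose carbonyl carbon already is C2 with its ring B oxygen, and C4 is an acyl carbon. The cut is convergent and gives halves of similar size. The acyl donor is hindered and electron-rich and the enolate is stabilised, so the acid is activated as 28 rather than used as its methyl ester.

16 ⇒ 15 ⇒ 14. The methoxymethyl O–C bond is cut and the acid is taken back to the methyl ester. This leads to the arene that the cycloaddition gives directly. The forward steps must alkylate a chelated phenol and saponify a doubly ortho-substituted benzoate.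

14 ⇒ 9 + 11 (through 12 and 13). C4a–C5 and C8–C8a are cut. Ring A falls into a four-carbon diene that already contains ring D and a two-carbon alkyne that carries the ester and the bromine. The gain is a whole benzene ring with the C5/C8a differentiation built in. The forward step needs one regiochemistry of cycloaddition, aromatisation by loss of silanol, and survival of the C–Br bond.

11 ⇒ 10. The C–Br bond is cut; the forward step is electrophilic bromination of a terminal alkyne.

9 ⇒ 7 (through 8) ⇒ 6. Both O–Si bonds are cut and the acid is taken back to its methyl ester. A bis(silyl) acetal leaves no doubt that C5 ends as a free hydroxyl. The forward step needs γ-deprotonation of the silyl ester and O-silylation, and the acid must be isolated without hydrating its enol ether.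

6 ⇒ 5 ⇒ 3 + 4. The exocyclic C=C is cut (dehydration of a hemiketal), then the C–C bond between the acetate α-carbon and the lactone carbonyl. The forward steps need single addition of an ester enolate to a lactone and elimination toward the conjugated enol ether.

3 ⇒ 1 (through 2). One C–CH3 bond and the lactone C–O bond are cut. The forward step is ketone-selective Grignard addition followed by lactonisation.

27 ⇒ 26 ⇒ 23 + 24 (through 25). The tetrahydropyranyl O–C bond is cut, then the C1'–C3 bond and the O(C2')–C2 bond. Raising ring B to the quinone level makes C1' electrophilic, and the ring E oxygen directs a ketene acetal to that carbon. The forward step needs regioselective conjugate addition and lactonisation on the neighbouring oxygen.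

23 ⇒ 22 ⇒ 21 ⇒ 19 + 20. The quinone is taken back to the hydroquinone dimethyl ether, ring E is opened (C3'–C and O–CMe2, a pericyclic cascade in the forward direction), and the propargylic ether O–C bond is cut. The forward steps need rearrangement to the only free ortho position and oxidative demethylation in the presence of the ring E olefin.

19 ⇒ 17 (through 18). The C4'–O bond is traced back to a formyl group. The forward step is a Dakin-type oxidation, in which the aldehyde carbon serves only as a latent hydroxyl.

## Other disconnections considered

Alternative 1: The cut removes C2 altogether (C2–C3, C2–O1, C2–O on C2'). The precursor is deoxybenzoin A1 and the product is the 5-O-methyl, 5'-O-methoxymethyl ether A2. In the forward step the C3 enolate of A1 bonds to the carbon of CS2, double S-methylation with MeI turns that carbon into a twofold electrophile, and the phenoxides on C8a and C2' displace both methylthio groups. In its favour: three bonds and two rings form in one flask, C2 comes from a cheap one-carbon reagent, and no transition metal is needed. On bonds formed per operation this is better than the chosen key step (two bonds, one ring). Against it here: A1 needs a ring A with free C8a–OH, methylated C5–O and ring D on C8, so the ring A differentiation is moved into the synthesis of A1 rather than solved. MeI in the presence of three oxyanions invites O-methylation. A2 still needs cleavage of the chelated C5 methyl ether by a Lewis acid next to the tertiary ethers and the ring E olefin, plus acetal removal. On stereochemistry the two plans are equal (none). On regiocontrol of ring A the chosen plan is stronger. On step count the alternative would be equal or shorter only if A1 were available in few steps, which the angular ring D makes doubtful.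

Alternative 2: The cut removes the C8–CH2 bond and the bonds of ring E (C3'–CH, O–CMe2). The precursor is the 7-O-(1,1-dimethylallyl) 4'-O-(1,1-dimethylpropargyl) diether A3 and the product is the 8-prenyl compound A4. Heating A3 triggers an allyl Claisen shift to C8 and a propargyl Claisen shift to C3'; the latter is followed by hydrogen shift and oxa-6π closure of ring E. In its favour: the key step is thermal, reagent-free and fully atom-economic, and both C5 units are added late to a simple core. On these points it is better than the chosen plan. Against it here: the allyl unit can migrate to C6 as well as C8, and nothing in A3 decides between them. Ring D must then be closed by acid-mediated addition of the C7 hydroxyl to the prenyl olefin while the acid-sensitive ring E is present. A3 itself requires the whole coumaronochromone core and two tertiary ether formations on differentiated phenols. The plans are equal in having no stereochemical issue. The chosen plan is stronger on regiochemical certainty and avoids the acid cyclisation. Step economy is comparable only if the core of A3 is short to make.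

Alternative 3: The cut is the O–C2' bond of the furan. The precursor is the 3-aryl-4-methoxycoumarin A5 and the product is the 5-O-methyl ether A6. PhI(OAc)2 in hexafluoroisopropanol oxidises the C5' phenol of A5, the lactone carbonyl oxygen attacks the para carbon C2', and loss of the O4 methyl group turns the coumarin into the chromone. In its favour: the C2' oxygen is introduced by C–H functionalisation, so the ring B building block needs only two oxygens. The step is metal-free, and A5 could be assembled convergently by cross-coupling. On ring B simplicity this is better than the chosen plan, which has to build a trioxygenated ring B. Against it here: the oxidant meets an electron-rich phenol that also carries the ring E olefin, and the cyclised product is a para-alkoxyphenol open to further oxidation. A5 needs the same C8a/C5 differentiation on ring A, here as lactone oxygen against methyl ether. A6 still requires Lewis-acid cleavage of the C5 methyl ether. The plans are equal on stereochemistry. The chosen plan is stronger in being redox-neutral after ring B is made and in solving ring A directly. Step count is likely similar.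

Key step: step 7

Remarks on the chemistry:
- Atom labels are those of the isoflavone skeleton of the target unless "chroman numbering" or "chromene numbering" is stated.
- The ring B partner must be a benzofuran-2(3H)-one (γ-lactone); only that isomer supplies C2 with both of its oxygens.
- Compounds 6, 7 and 8 are drawn as (E)-isomers; the (Z)-isomers would give the same diene 9.
- Compounds 27, 29 and 30 are racemic at the tetrahydropyranyl acetal carbon, 5 and 12 are racemic, and 29 is drawn as the keto tautomer of a largely enolised compound. None of these centres survives to 31.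
- Ring B is made from the dimethyl ether of the hydroquinone aldehyde (17), whose formyl group is used as a latent hydroxyl.
- The ester 15 is not used directly in the fragment coupling; it is saponified and activated, because a doubly ortho-substituted, electron-rich benzoate is a poor partner for a stabilised enolate.

Step 1
Reactants: 1 methyl 5-oxohexanoate
Product: 3 6,6-dimethyltetrahydro-2H-pyran-2-one, via hydroxy ester alkoxide 2 (not isolated)
Conditions: MeMgBr (1.05 equiv), THF, −40 → 0 °C; then 1 M HCl, rt
Reagents that add atoms: methylmagnesium bromide, C[Mg]Br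
Why: Grignard addition is selective for the ketone over the less electrophilic ester at low temperature; the tertiary alkoxide 2 closes the δ-lactone by intramolecular transesterification on warming and acidic work-up.

Step 2
Reactants: 3 6,6-dimethyltetrahydro-2H-pyran-2-one; 4 methyl acetate
Product: 5 methyl 2-(2-hydroxy-6,6-dimethyltetrahydro-2H-pyran-2-yl)acetate (racemic hemiketal)
Conditions: 4, LiN(iPr)2 (1.5 equiv), THF, −78 °C; then 3, −78 °C; AcOH quench at −78 °C
Reagents that add atoms: none
Why: Claisen-type addition of the lithium ester enolate to the lactone carbonyl; the tetrahedral lithium alkoxide persists at −78 °C, so only one addition occurs and cold protonation gives the hemiketal (in equilibrium with its open β-keto ester tautomer). The hemiketal centre is racemic and is removed in step 3.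

Step 3
Reactants: 5 methyl 2-(2-hydroxy-6,6-dimethyltetrahydro-2H-pyran-2-yl)acetate
Product: 6 methyl (E)-2-(6,6-dimethyltetrahydro-2H-pyran-2-ylidene)acetate
Conditions: MsCl, Et3N, CH2Cl2, 0 °C → rt
Reagents that add atoms: none
Why: Sulfonylation of the anomeric hydroxyl, ionisation to the oxocarbenium ion and loss of the acidic α-proton give the conjugated exocyclic enol ether (a vinylogous carbonate); the (E)-isomer should predominate and the geometry is irrelevant for step 5.

Step 4
Reactants: 6 methyl (E)-2-(6,6-dimethyltetrahydro-2H-pyran-2-ylidene)acetate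
Product: 7 (E)-2-(6,6-dimethyltetrahydro-2H-pyran-2-ylidene)acetic acid
Conditions: LiOH, THF/MeOH/H2O, 50 °C; then 1 M HCl to pH 4, 0 °C, rapid extraction
Reagents that add atoms: lithium hydroxide, [Li+].[OH-]
Why: Saponification of the deactivated β-alkoxyacrylate needs gentle heating; cold protonation at pH 4 avoids hydration of the enol ether, which would open the way to decarboxylation.

Step 5
Reactants: 7 (E)-2-(6,6-dimethyltetrahydro-2H-pyran-2-ylidene)acetic acid
Product: 9 6-[2,2-bis(trimethylsilyloxy)vinyl]-2,2-dimethyl-3,4-dihydro-2H-pyran, via silyl ester 8 (not isolated)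
Conditions: Me3SiCl, Et3N, THF, 0 °C; then LiN(iPr)2, −78 °C; Me3SiCl, −78 °C → rt; non-aqueous work-up (pentane, filtration, short-path distillation)
Reagents that add atoms: chlorotrimethylsilane, C[Si](C)(C)Cl
Why: The silyl ester is deprotonated at the γ-methylene (syn to the carbonyl in the (E)-isomer) to give the extended dienolate, and O-silylation by the hard silyl chloride gives the vinylketene bis(silyl) acetal with the enol ether double bond moved into the ring; this is the standard route to bis(silyl) ketene acetals from silyl esters.

Step 6
Reactants: 10 methyl propiolate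
Product: 11 methyl 3-bromopropiolate
Conditions: NBS, AgNO3 (10 mol %), acetone, rt
Reagents that add atoms: N-bromosuccinimide, O=C1CCC(=O)N1Br
Why: Silver-catalysed electrophilic bromination of the terminal alkyne through the silver acetylide, the usual preparation of 3-bromopropiolates.

Step 7
Reactants: 9 6-[2,2-bis(trimethylsilyloxy)vinyl]-2,2-dimethyl-3,4-dihydro-2H-pyran; 11 methyl 3-bromopropiolate
Product: 14 methyl 5-bromo-7-hydroxy-2,2-dimethylchroman-6-carboxylate, via cycloadduct 12 (not isolated), via aryl silyl ether 13 (not isolated)
Conditions: PhMe, 0 → 60 °C, Ar, no Lewis acid; then 1 M HCl, THF, rt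
Reagents that add atoms: none
Why: This is a normal-electron-demand Diels–Alder reaction of a trioxygenated diene with an acceptor alkyne, closest in type to vinylketene acetal/alkynoate benzannulations that aromatise by loss of alcohol or silanol. The largest HOMO coefficient of 9 lies on the ring enol ether carbon (future C8), which bonds to the bromine-bearing β-carbon of 11 (future C8a), while the ketene acetal carbon (future C5) bonds to the α-carbon (future C4a); bond formation may be concerted but asynchronous, or may pass through a Michael adduct that closes in a Mukaiyama-type step, and both paths lead to 12. Ring A closes as a six-membered carbocycle in a (4+2) mode, and the s-cis diene is accessible because the inside substituent on the C8 terminus is hydrogen. In 12 the silyl ketal carbon C5 and the C8 hydrogen are 1,4-related across the cyclohexa-1,4-diene, so loss of Me3SiOH gives the arene 13, whose silyl ether is cleaved by the dilute acid. No stereocentre is formed that survives: the only sp3 centre of 12 (C8, racemic) becomes aromatic. The step needs regioselectivity, which is secured by the matched polarity of the two partners and by ring D being part of the diene, so bromine can only end next to the ring D carbon and the hydroxyl on C5. It also needs chemoselectivity for cycloaddition over addition–elimination at the C–Br carbon, which is favoured by a non-polar solvent, moderate temperature and the absence of Lewis acid.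

Step 8
Reactants: 14 methyl 5-bromo-7-hydroxy-2,2-dimethylchroman-6-carboxylate
Product: 15 methyl 5-bromo-7-(methoxymethoxy)-2,2-dimethylchroman-6-carboxylate
Conditions: NaH, MOMCl, DMF, 0 °C → rt
Reagents that add atoms: chloromethyl methyl ether, COCCl
Why: Williamson-type O-alkylation of the chelated phenoxide; the acetal masks the C5 oxygen, which would otherwise open the lactone of the ring B half after step 16.

Step 9
Reactants: 15 methyl 5-bromo-7-(methoxymethoxy)-2,2-dimethylchroman-6-carboxylate
Product: 16 5-bromo-7-(methoxymethoxy)-2,2-dimethylchroman-6-carboxylic acid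
Conditions: KOH, DMSO/H2O, 80 °C; then 1 M HCl to pH 4, 0 °C
Reagents that add atoms: potassium hydroxide, [K+].[OH-]
Why: Saponification of a doubly ortho-substituted benzoate needs a dipolar solvent and heat, which the acetal, the aryl bromide and the chroman tolerate; cold acidification to pH 4 keeps the MOM ether.

Step 10
Reactants: 17 2,5-dimethoxybenzaldehyde
Product: 19 2,5-dimethoxyphenol, via aryl formate 18 (not isolated)
Conditions: mCPBA, CH2Cl2, 0 °C → rt; then NaOH, MeOH/H2O, rt; HCl work-up
Reagents that add atoms: 3-chloroperoxybenzoic acid, OOC(=O)c1cccc(Cl)c1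
Why: Dakin-type oxidation: Baeyer–Villiger aryl migration of the electron-rich aldehyde gives the formate, which is hydrolysed to the phenol that will become the ring E oxygen on C4'.

Step 11
Reactants: 19 2,5-dimethoxyphenol; 20 3-chloro-3-methylbut-1-yne
Product: 21 1,4-dimethoxy-2-[(2-methylbut-3-yn-2-yl)oxy]benzene
Conditions: CuCl2 (1 mol %), DBU, MeCN, 0 °C → rt
Reagents that add atoms: none
Why: Copper-catalysed propargylic substitution of the tertiary chloride by the phenoxide, the standard way to aryl 1,1-dimethylpropargyl ethers.

Step 12
Reactants: 21 1,4-dimethoxy-2-[(2-methylbut-3-yn-2-yl)oxy]benzene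
Product: 22 5,8-dimethoxy-2,2-dimethyl-2H-chromene
Conditions: o-xylene, 140 °C
Reagents that add atoms: none
Why: Aromatic propargyl Claisen rearrangement to the only free ortho position, followed by tautomerisation, 1,5-hydrogen shift and oxa-6π electrocyclisation, gives the 2,2-dimethylchromene (ring E on C3'/C4'–O).

Step 13
Reactants: 22 5,8-dimethoxy-2,2-dimethyl-2H-chromene
Product: 23 2,2-dimethyl-2H-chromene-5,8-dione
Conditions: (NH4)2Ce(NO3)6 (2.5 equiv), MeCN/H2O, 0 °C
Reagents that add atoms: water, O
Why: Oxidative demethylation of a para-dimethoxyarene by the one-electron oxidant; water attacks the radical cation at the methoxy-bearing carbons and methanol leaves, a reaction that tolerates the conjugated chromene olefin at 0 °C.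

Step 14
Reactants: 23 2,2-dimethyl-2H-chromene-5,8-dione; 24 1,1-dimethoxyethene
Product: 26 5-hydroxy-7,7-dimethyl-3,7-dihydro-2H-furo[2,3-f]chromen-2-one, via cyclic ortho ester 25 (not isolated)
Conditions: 24 (1.5 equiv), MeCN, 0 °C → rt; then 1 M HCl, THF, rt
Reagents that add atoms: water, O
Why: Conjugate addition of a ketene acetal to a quinone (a known route to 5-hydroxybenzofuran-2-ones): in chromene numbering the C5 carbonyl is a vinylogous ester of the ring oxygen, so the nucleophile adds at C6, β to the more electrophilic C8 carbonyl. Tautomerisation to the hydroquinone and capture of the dialkoxycarbenium ion by the C5 hydroxyl give 25, which dilute acid hydrolyses to the γ-lactone.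

Step 15
Reactants: 26 5-hydroxy-7,7-dimethyl-3,7-dihydro-2H-furo[2,3-f]chromen-2-one
Product: 27 7,7-dimethyl-5-[(tetrahydro-2H-pyran-2-yl)oxy]-3,7-dihydro-2H-furo[2,3-f]chromen-2-one (racemic)
Conditions: 3,4-dihydro-2H-pyran, PPTS (10 mol %), CH2Cl2, rt
Reagents that add atoms: 3,4-dihydro-2H-pyran, C1=COCCC1
Why: Acid-catalysed addition of the phenol to the enol ether; acid catalysis is chosen because basic alkylation would also alkylate the acidic lactone methylene. The acetal carbon forms as a racemate and is removed in step 18.

Step 16
Reactants: 16 5-bromo-7-(methoxymethoxy)-2,2-dimethylchroman-6-carboxylic acid; 27 7,7-dimethyl-5-[(tetrahydro-2H-pyran-2-yl)oxy]-3,7-dihydro-2H-furo[2,3-f]chromen-2-one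
Product: 29 3-{[5-bromo-7-(methoxymethoxy)-2,2-dimethylchroman-6-yl]carbonyl}-7,7-dimethyl-5-[(tetrahydro-2H-pyran-2-yl)oxy]-3,7-dihydro-2H-furo[2,3-f]chromen-2-one, via acyl imidazolide 28 (not isolated)
Conditions: 16, 1,1'-carbonyldiimidazole, THF, rt; solution added to 27, NaH (3.3 equiv), THF, 0 → 50 °C; AcOH quench
Reagents that add atoms: none
Why: Claisen-type C-acylation of the sodium lactone enolate by the acyl imidazolide; excess base deprotonates the 1,3-dicarbonyl product, which makes the acylation irreversible, and any O-acylated enol ester is itself an acyl donor that funnels to the C-acylated enolate.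

Step 17
Reactants: 29 3-{[5-bromo-7-(methoxymethoxy)-2,2-dimethylchroman-6-yl]carbonyl}-7,7-dimethyl-5-[(tetrahydro-2H-pyran-2-yl)oxy]-3,7-dihydro-2H-furo[2,3-f]chromen-2-one
Product: 30 5-O-(methoxymethyl)-5'-O-(tetrahydro-2H-pyran-2-yl)formosanatin D (racemic at the acetal carbon)
Conditions: CuI (10 mol %), 1,10-phenanthroline (20 mol %), Cs2CO3 (2 equiv), DMF, 90 °C, Ar
Reagents that add atoms: none
Why: Ullmann-type intramolecular O-arylation: the enolate oxygen on C2 displaces bromide from C8a, which is activated by the ortho acyl group, and ring C closes as a six-membered ring, as in chromone syntheses from 1-(2-haloaryl)-1,3-dicarbonyl compounds.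

Step 18
Reactants: 30 5-O-(methoxymethyl)-5'-O-(tetrahydro-2H-pyran-2-yl)formosanatin D
Product: 31 formosanatin D
Conditions: 3 M HCl (aq.), MeOH/THF, 45 °C
Reagents that add atoms: none
Why: Acid-catalysed acetal exchange removes the methoxymethyl and tetrahydropyranyl groups together; dilute acid at moderate temperature should spare the ring E olefin, the tertiary ethers and C2.

Compound list

1 | methyl 5-oxohexanoate | CC(=O)CCCC(=O)OC | starting material
2 | methyl 5-hydroxy-5-methylhexanoate (as its magnesium alkoxide) | COC(=O)CCCC(C)(C)O | intermediate (not isolated)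
3 | 6,6-dimethyltetrahydro-2H-pyran-2-one | CC1(C)CCCC(=O)O1 | intermediate
4 | methyl acetate | CC(=O)OC | starting material
5 | methyl 2-(2-hydroxy-6,6-dimethyltetrahydro-2H-pyran-2-yl)acetate (racemic) | COC(=O)CC1(O)CCCC(C)(C)O1 | intermediate
6 | methyl (E)-2-(6,6-dimethyltetrahydro-2H-pyran-2-ylidene)acetate | COC(=O)/C=C1\CCCC(C)(C)O1 | intermediate
7 | (E)-2-(6,6-dimethyltetrahydro-2H-pyran-2-ylidene)acetic acid | OC(=O)/C=C1\CCCC(C)(C)O1 | intermediate
8 | trimethylsilyl (E)-2-(6,6-dimethyltetrahydro-2H-pyran-2-ylidene)acetate | C[Si](C)(C)OC(=O)/C=C1\CCCC(C)(C)O1 | intermediate (not isolated)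
9 | 6-[2,2-bis(trimethylsilyloxy)vinyl]-2,2-dimethyl-3,4-dihydro-2H-pyran | C[Si](C)(C)OC(O[Si](C)(C)C)=CC1=CCCC(C)(C)O1 | intermediate
10 | methyl propiolate | C#CC(=O)OC | starting material
11 | methyl 3-bromopropiolate | COC(=O)C#CBr | intermediate
12 | methyl 5-bromo-2,2-dimethyl-7,7-bis(trimethylsilyloxy)-3,4,4a,7-tetrahydro-2H-chromene-6-carboxylate (racemic) | COC(=O)C1=C(Br)C2CCC(C)(C)OC2=CC1(O[Si](C)(C)C)O[Si](C)(C)C | intermediate (not isolated)
13 | methyl 5-bromo-2,2-dimethyl-7-(trimethylsilyloxy)chroman-6-carboxylate | COC(=O)c1c(O[Si](C)(C)C)cc2OC(C)(C)CCc2c1Br | intermediate (not isolated)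
14 | methyl 5-bromo-7-hydroxy-2,2-dimethylchroman-6-carboxylate | COC(=O)c1c(O)cc2OC(C)(C)CCc2c1Br | intermediate
15 | methyl 5-bromo-7-(methoxymethoxy)-2,2-dimethylchroman-6-carboxylate | COCOc1cc2OC(C)(C)CCc2c(Br)c1C(=O)OC | intermediate
16 | 5-bromo-7-(methoxymethoxy)-2,2-dimethylchroman-6-carboxylic acid | COCOc1cc2OC(C)(C)CCc2c(Br)c1C(=O)O | intermediate
17 | 2,5-dimethoxybenzaldehyde | COc1ccc(OC)c(C=O)c1 | starting material
18 | 2,5-dimethoxyphenyl formate | COc1ccc(OC)c(OC=O)c1 | intermediate (not isolated)
19 | 2,5-dimethoxyphenol | COc1ccc(OC)c(O)c1 | intermediate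
20 | 3-chloro-3-methylbut-1-yne | C#CC(C)(C)Cl | starting material
21 | 1,4-dimethoxy-2-[(2-methylbut-3-yn-2-yl)oxy]benzene | C#CC(C)(C)Oc1cc(OC)ccc1OC | intermediate
22 | 5,8-dimethoxy-2,2-dimethyl-2H-chromene | COc1ccc(OC)c2OC(C)(C)C=Cc12 | intermediate
23 | 2,2-dimethyl-2H-chromene-5,8-dione | CC1(C)C=CC2=C(O1)C(=O)C=CC2=O | intermediate
24 | 1,1-dimethoxyethene | C=C(OC)OC | starting material
25 | 2,2-dimethoxy-7,7-dimethyl-3,7-dihydro-2H-furo[2,3-f]chromen-5-ol | COC1(OC)Cc2cc(O)c3OC(C)(C)C=Cc3c2O1 | intermediate (not isolated)
26 | 5-hydroxy-7,7-dimethyl-3,7-dihydro-2H-furo[2,3-f]chromen-2-one (γ-lactone on chromene C5–O/C6–CH2, hydroxyl on chromene C8) | O=C1Cc2cc(O)c3OC(C)(C)C=Cc3c2O1 | intermediate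
27 | 7,7-dimethyl-5-[(tetrahydro-2H-pyran-2-yl)oxy]-3,7-dihydro-2H-furo[2,3-f]chromen-2-one (racemic) | O=C1Cc2cc(OC3CCCCO3)c3OC(C)(C)C=Cc3c2O1 | intermediate
28 | [5-bromo-7-(methoxymethoxy)-2,2-dimethylchroman-6-yl](1H-imidazol-1-yl)methanone | COCOc1cc2OC(C)(C)CCc2c(Br)c1C(=O)n1ccnc1 | intermediate (not isolated)
29 | 3-{[5-bromo-7-(methoxymethoxy)-2,2-dimethylchroman-6-yl]carbonyl}-7,7-dimethyl-5-[(tetrahydro-2H-pyran-2-yl)oxy]-3,7-dihydro-2H-furo[2,3-f]chromen-2-one (keto tautomer drawn; racemic acetal carbon) | COCOc1cc2OC(C)(C)CCc2c(Br)c1C(=O)C3C(=O)Oc4c3cc(OC5CCCCO5)c6OC(C)(C)C=Cc46 | intermediate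
30 | 5-O-(methoxymethyl)-5'-O-(tetrahydro-2H-pyran-2-yl)formosanatin D (racemic acetal carbon) | CC1(C)C=Cc2c(c(OC6CCCCO6)cc3c2oc2oc4c5c(cc(OCOC)c4c(=O)c23)OC(C)(C)CC5)O1 | intermediate
31 | formosanatin D | CC1(C)C=Cc2c(c(O)cc3c2oc2oc4c5c(cc(O)c4c(=O)c23)OC(C)(C)CC5)O1 | target

Total step count: 18. Longest linear sequence: 11 steps (steps 1, 2, 3, 4, 5, 7, 8, 9, 16, 17, 18). Ring B is made in steps 10–15 and the bromoalkyne in step 6.

Least certain steps

Step 7 (key step). The most likely failure is addition–elimination at the bromine-bearing alkyne carbon (net alkynylation of the diene terminus) or bromine transfer to the very electron-rich diene, both of which compete with cycloaddition. Hydrolysis of the silyl ketene acetal by adventitious acid would also consume 9. The fallback sets out from 10 and 9 and places the halogen after the ring is built. Compound 10 is stannylated (LiN(iPr)2, THF, −78 °C; Bu3SnCl) to methyl 3-(tributylstannyl)propiolate F1, which has no leaving group on the β-carbon. Cycloaddition of 9 with F1 (PhMe, 80 °C; then K2CO3, MeOH) under the same ester-controlled polarity should give methyl 7-hydroxy-2,2-dimethyl-5-(tributylstannyl)chroman-6-carboxylate F2. Ipso-bromodestannylation (NBS, CH2Cl2, −78 °C), which should be much faster than substitution at the hindered carbon between the two ring oxygens, returns to the route at 14.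

Step 5. Incomplete γ-deprotonation, attack of the amide base at silicon, or hydrolysis of the moisture-sensitive bis(silyl) acetal during isolation may limit the supply of 9; the acid 7 may also decarboxylate if its enol ether is hydrated before silylation. The fallback sets out from 6 and avoids both the acid and the silyl ester. Direct γ-deprotonation and silylation of 6 (LiN(iPr)2, THF, −78 °C; Me3SiCl) gives the mixed ketene acetal 6-[2-methoxy-2-(trimethylsilyloxy)vinyl]-2,2-dimethyl-3,4-dihydro-2H-pyran F3. Its cycloaddition with 11 under the conditions of step 7, with acidic work-up that removes methanol and the silyl group from the mixed ketal, returns to the route at 14. The price is the possibility that some C5 methyl ether forms by loss of silanol instead.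

Step 14. The ketene acetal may add to the other quinone CH (chromene C7), may undergo cycloaddition across a quinone C=C or C=O, or the vinylquinone may dimerise before it is trapped. The fallback sets out from 19 and fixes the regiochemistry by bromination para to a phenol. NBS (MeCN, 0 °C) gives 4-bromo-2,5-dimethoxyphenol F4. Etherification with 20 as in step 11 gives 1-bromo-2,5-dimethoxy-4-[(2-methylbut-3-yn-2-yl)oxy]benzene F5, and rearrangement as in step 12 gives 6-bromo-5,8-dimethoxy-2,2-dimethyl-2H-chromene F6. Pd-catalysed α-arylation with the Reformatsky reagent BrZnCH2CO2tBu (Pd(dba)2, P(tBu)3, THF, rt) gives tert-butyl 2-(5,8-dimethoxy-2,2-dimethyl-2H-chromen-6-yl)acetate F7. Oxidative demethylation as in step 13 gives tert-butyl 2-(2,2-dimethyl-5,8-dioxo-5,8-dihydro-2H-chromen-6-yl)acetate F8, and reduction (Na2S2O4, H2O/EtOAc) gives tert-butyl 2-(5,8-dihydroxy-2,2-dimethyl-2H-chromen-6-yl)acetate F9. Lactonisation (TsOH, PhMe, 80 °C) returns to the route at 26.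

Step 16. O-acylation without acyl transfer to carbon, slow reaction of the hindered acyl donor, or self-condensation of the lactone enolate may prevent clean formation of the C3–C4 bond. The fallback sets out from 15 and uses an aldehyde, a far better electrophile, followed by oxidation. Reduction (iBu2AlH, CH2Cl2, −78 → 0 °C) gives [5-bromo-7-(methoxymethoxy)-2,2-dimethylchroman-6-yl]methanol F10, and MnO2 (CH2Cl2, rt) gives 5-bromo-7-(methoxymethoxy)-2,2-dimethylchroman-6-carbaldehyde F11. Aldol addition of the lithium enolate of 27 (LiN(SiMe3)2, THF, −78 °C, cold quench) gives 3-{[5-bromo-7-(methoxymethoxy)-2,2-dimethylchroman-6-yl](hydroxy)methyl}-7,7-dimethyl-5-[(tetrahydro-2H-pyran-2-yl)oxy]-3,7-dihydro-2H-furo[2,3-f]chromen-2-one F12 as a diastereomer mixture. Oxidation (2-iodoxybenzoic acid, DMSO, rt) returns to the route at 29.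

Step 17. C–O bond formation at a bromide flanked by two ortho substituents may be slow, so that reductive loss of bromine or cleavage of the lactone by carbonate and traces of water take over at the temperature required. The fallback sets out from 15 and changes the leaving group so that ring closure can run at lower temperature. An aromatic Finkelstein reaction (CuI, NaI, N,N'-dimethylethylenediamine, dioxane, 110 °C) gives methyl 5-iodo-7-(methoxymethoxy)-2,2-dimethylchroman-6-carboxylate F13. Saponification as in step 9 gives 5-iodo-7-(methoxymethoxy)-2,2-dimethylchroman-6-carboxylic acid F14, and 1,1'-carbonyldiimidazole gives [5-iodo-7-(methoxymethoxy)-2,2-dimethylchroman-6-yl](1H-imidazol-1-yl)methanone F15. Acylation of 27 as in step 16 gives 3-{[5-iodo-7-(methoxymethoxy)-2,2-dimethylchroman-6-yl]carbonyl}-7,7-dimethyl-5-[(tetrahydro-2H-pyran-2-yl)oxy]-3,7-dihydro-2H-furo[2,3-f]chromen-2-one F16. Its ring closure (CuI, Cs2CO3, DMF, at or below 60 °C) returns to the route at 30.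

Further compounds

F1 | step 7 | methyl 3-(tributylstannyl)propiolate | CCCC[Sn](CCCC)(CCCC)C#CC(=O)OC
F2 | step 7 | methyl 7-hydroxy-2,2-dimethyl-5-(tributylstannyl)chroman-6-carboxylate | COC(=O)c1c(O)cc2OC(C)(C)CCc2c1[Sn](CCCC)(CCCC)CCCC
F3 | step 5 | 6-[2-methoxy-2-(trimethylsilyloxy)vinyl]-2,2-dimethyl-3,4-dihydro-2H-pyran | COC(O[Si](C)(C)C)=CC1=CCCC(C)(C)O1
F4 | step 14 | 4-bromo-2,5-dimethoxyphenol | Oc1cc(OC)c(Br)cc1OC
F5 | step 14 | 1-bromo-2,5-dimethoxy-4-[(2-methylbut-3-yn-2-yl)oxy]benzene | C#CC(C)(C)Oc1cc(OC)c(Br)cc1OC
F6 | step 14 | 6-bromo-5,8-dimethoxy-2,2-dimethyl-2H-chromene | COc1cc(Br)c(OC)c2C=CC(C)(C)Oc12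
F7 | step 14 | tert-butyl 2-(5,8-dimethoxy-2,2-dimethyl-2H-chromen-6-yl)acetate | COc1cc(CC(=O)OC(C)(C)C)c(OC)c2C=CC(C)(C)Oc12
F8 | step 14 | tert-butyl 2-(2,2-dimethyl-5,8-dioxo-5,8-dihydro-2H-chromen-6-yl)acetate | CC1(C)C=CC2=C(O1)C(=O)C=C(CC(=O)OC(C)(C)C)C2=O
F9 | step 14 | tert-butyl 2-(5,8-dihydroxy-2,2-dimethyl-2H-chromen-6-yl)acetate | CC1(C)C=Cc2c(O1)c(O)cc(CC(=O)OC(C)(C)C)c2O
F10 | step 16 | [5-bromo-7-(methoxymethoxy)-2,2-dimethylchroman-6-yl]methanol | COCOc1cc2OC(C)(C)CCc2c(Br)c1CO
F11 | step 16 | 5-bromo-7-(methoxymethoxy)-2,2-dimethylchroman-6-carbaldehyde | COCOc1cc2OC(C)(C)CCc2c(Br)c1C=O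
F12 | step 16 | 3-{[5-bromo-7-(methoxymethoxy)-2,2-dimethylchroman-6-yl](hydroxy)methyl}-7,7-dimethyl-5-[(tetrahydro-2H-pyran-2-yl)oxy]-3,7-dihydro-2H-furo[2,3-f]chromen-2-one (diastereomer mixture) | COCOc1cc2OC(C)(C)CCc2c(Br)c1C(O)C3C(=O)Oc4c3cc(OC5CCCCO5)c6OC(C)(C)C=Cc46
F13 | step 17 | methyl 5-iodo-7-(methoxymethoxy)-2,2-dimethylchroman-6-carboxylate | COCOc1cc2OC(C)(C)CCc2c(I)c1C(=O)OC
F14 | step 17 | 5-iodo-7-(methoxymethoxy)-2,2-dimethylchroman-6-carboxylic acid | COCOc1cc2OC(C)(C)CCc2c(I)c1C(=O)O
F15 | step 17 | [5-iodo-7-(methoxymethoxy)-2,2-dimethylchroman-6-yl](1H-imidazol-1-yl)methanone | COCOc1cc2OC(C)(C)CCc2c(I)c1C(=O)n1ccnc1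
F16 | step 17 | 3-{[5-iodo-7-(methoxymethoxy)-2,2-dimethylchroman-6-yl]carbonyl}-7,7-dimethyl-5-[(tetrahydro-2H-pyran-2-yl)oxy]-3,7-dihydro-2H-furo[2,3-f]chromen-2-one | COCOc1cc2OC(C)(C)CCc2c(I)c1C(=O)C3C(=O)Oc4c3cc(OC5CCCCO5)c6OC(C)(C)C=Cc46
A1 | alternative 1 | 1-(5-hydroxy-7-methoxy-2,2-dimethylchroman-6-yl)-2-[5-hydroxy-8-(methoxymethoxy)-2,2-dimethyl-2H-chromen-6-yl]ethan-1-one | COc1cc2OC(C)(C)CCc2c(O)c1C(=O)Cc1cc(OCOC)c2OC(C)(C)C=Cc2c1O
A2 | alternative 1 | 5-O-methyl-5'-O-(methoxymethyl)formosanatin D | CC1(C)C=Cc2c(c(OCOC)cc3c2oc2oc4c5c(cc(OC)c4c(=O)c23)OC(C)(C)CC5)O1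
A3 | alternative 2 | 5-hydroxy-5'-(methoxymethoxy)coumaronochromone 7-O-(2-methylbut-3-en-2-yl) 4'-O-(2-methylbut-3-yn-2-yl) diether | O=c1c2c(O)cc(OC(C)(C)C=C)cc2oc2oc3cc(OC(C)(C)C#C)c(OCOC)cc3c12
A4 | alternative 2 | 5,7-dihydroxy-8-prenyl-5'-(methoxymethoxy)coumaronochromone with ring E closed | CC1(C)C=Cc2c(c(OCOC)cc3c2oc2oc4c(CC=C(C)C)c(O)cc(O)c4c(=O)c23)O1
A5 | alternative 3 | 4,5-dimethoxy-3-(8-hydroxy-2,2-dimethyl-2H-chromen-6-yl)coumarin with ring D fused at C7–O/C8 | COc1cc2OC(C)(C)CCc2c2oc(=O)c(c(OC)c12)-c1cc(O)c2OC(C)(C)C=Cc2c1
A6 | alternative 3 | 5-O-methylformosanatin D | CC1(C)C=Cc2c(c(O)cc3c2oc2oc4c5c(cc(OC)c4c(=O)c23)OC(C)(C)CC5)O1
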